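Ring labels: A is the fused resorcinol ring, B the fused catechol ring, C the six-membered carbocycle, D the central monophenol ring, E the pendant catechol ring, F the seven-membered carbocycle. M1 is the CH common to C and F, and M2 is the CH that carries E.
Retrosynthetic cuts, in order: seven O–H back to O–Me, then the A–D biaryl bond (opens ring C), then the CH2–ring A bond and the M1–H bond (back to a ketone at M1), then three bonds of ring B at once.
Enabling feature: ring B touches the skeleton only through its fusion bond with ring F (the carbons attached to M1 and M2). Both ring B carbons flanking that bond are CH, and the two oxygen-bearing carbons lie opposite it. Ring B is therefore an ethynyl group on the M1 carbon, an ethynyl group on M2 and a symmetrical C2 unit whose two boron atoms stand in for the catechol oxygens.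
Forward order: rings E and D are bought and joined through M2 (steps 1–9), rings B and F form together (step 10), ring A is attached (step 16), ring C closes (step 17), and global demethylation ends the route (step 18).
Stereochemistry: M2 (R in the target) comes from an auxiliary-controlled Evans benzylation. M1 (S) comes from a substrate-controlled hydroboration that places the hydrogens of M1 and M2 cis on ring F, as the target SMILES requires.
Key step: step 10

Assumption: bis(pinacolboryl)acetylene is taken as a purchasable catalogue reagent.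

Step 1
Reactants: 1 homoveratric acid; 2 (R)-4-benzyloxazolidin-2-one
Product: 4 (R)-4-benzyl-3-[(3,4-dimethoxyphenyl)acetyl]oxazolidin-2-one, via mixed pivalic anhydride 3 (not isolated)
Conditions: PivCl, Et3N, THF, −20 °C; then LiCl, 2, −20 °C to rt
Reagents that add atoms: pivaloyl chloride, CC(C)(C)C(=O)Cl (its acyl group is held only in 3)
Why: N-acylation through the mixed pivalic anhydride is the standard entry to Evans imides, because the hindered pivaloyl carbonyl steers the LiCl-activated auxiliary to the arylacetyl carbonyl and no stereocentre is touched.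

Step 2
Reactants: 4 imide; 5 3,5-dimethoxybenzyl bromide
Product: 7 (R)-4-benzyl-3-[(R)-2-(3,4-dimethoxyphenyl)-3-(3,5-dimethoxyphenyl)propanoyl]oxazolidin-2-one, via sodium Z-enolate 6 (not isolated)
Conditions: NaN(SiMe3)2 (1.0 equiv), THF, −78 °C; then 5, −78 to −30 °C
Reagents that add atoms: none
Why: Evans asymmetric alkylation, in which the chelated Z-enolate is shielded on one face by the benzyl group of the (R)-auxiliary, so the reactive benzylic bromide enters from the other face and sets M2 as the (R)-configured alpha carbon with the spatial arrangement of the target.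

Step 3
Reactants: 7 benzylated imide
Product: 8 (R)-2-(3,4-dimethoxyphenyl)-3-(3,5-dimethoxyphenyl)propan-1-ol
Conditions: LiBH4, H2O (1 equiv), Et2O, 0 °C
Reagents that add atoms: none
Why: Reductive auxiliary removal with LiBH4 attacks the exocyclic imide carbonyl selectively and without epimerisation, so M2 passes unchanged into the primary alcohol and the auxiliary is recovered.

Step 4
Reactants: 8 primary alcohol
Product: 9 (R)-2-(3,4-dimethoxyphenyl)-3-(3,5-dimethoxyphenyl)propanal
Conditions: Dess–Martin periodinane, CH2Cl2, 0 °C to rt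
Reagents that add atoms: none
Why: Dess–Martin oxidation is base-free and stops at the aldehyde, which makes it the mildest access to a configurationally labile alpha-aryl aldehyde that is carried on at once without chromatography.

Step 5
Reactants: 9 aldehyde
Product: 10 (S)-1,1-dibromo-3-(3,4-dimethoxyphenyl)-4-(3,5-dimethoxyphenyl)but-1-ene
Conditions: CBr4, PPh3, Zn, CH2Cl2, rt; then 9, 0 °C to rt
Reagents that add atoms: carbon tetrabromide, BrC(Br)(Br)Br
Why: First stage of the Corey–Fuchs alkyne synthesis, a Wittig-type dibromomethylenation with an ylide preformed over zinc so that the medium stays neutral and M2 is not enolised (the descriptor changes only because the priorities change).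

Step 6
Reactants: 10 dibromoalkene
Product: 11 (S)-3-(3,4-dimethoxyphenyl)-4-(3,5-dimethoxyphenyl)but-1-yne
Conditions: n-BuLi (2.1 equiv), THF, −78 °C; then H2O
Reagents that add atoms: none
Why: Second stage of the Corey–Fuchs synthesis, in which bromine–lithium exchange, a Fritsch–Buttenberg–Wiechell-type shift and deprotonation give the lithium acetylide, whose charge guards the neighbouring propargylic benzylic C–H of M2 against a second deprotonation at low temperature.

Step 7
Reactants: 11 terminal alkyne
Product: 12 2-[(S)-2-(3,4-dimethoxyphenyl)but-3-ynyl]-4,6-dimethoxybenzaldehyde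
Conditions: POCl3, DMF, 0 to 50 °C; then H2O
Reagents that add atoms: N,N-dimethylformamide, CN(C)C=O; water, O
Why: Vilsmeier–Haack formylation selects the most electron-rich ring, the 1,3-dimethoxyarene D, and attacks next to the side chain (para to one methoxy group, ortho to the other) as it does in 3,5-dimethoxytoluene, the two such positions being equivalent, while ring E and the alkyne stay inert.

Step 8
Reactants: 12 aldehyde; 13 ethynylmagnesium bromide
Product: 14 1-{2-[(S)-2-(3,4-dimethoxyphenyl)but-3-ynyl]-4,6-dimethoxyphenyl}prop-2-yn-1-ol (both carbinol epimers)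
Conditions: 13 (3 equiv), THF, 0 °C; then H2O
Reagents that add atoms: none
Why: 1,2-addition of an alkynyl Grignard reagent to an aryl aldehyde, run with excess reagent because the terminal alkyne of 12 takes up one equivalent reversibly, and the new carbinol centre needs no control since the next step erases it.

Step 9
Reactants: 14 propargylic alcohol
Product: 15 1-{2-[(S)-2-(3,4-dimethoxyphenyl)but-3-ynyl]-4,6-dimethoxyphenyl}prop-2-yn-1-one (the 1,8-diyne)
Conditions: MnO2, CH2Cl2, rt
Reagents that add atoms: none
Why: MnO2 oxidises benzylic propargylic alcohols selectively under neutral heterogeneous conditions, and filtration is the only work-up, so the Michael-accepting terminal ynone meets neither base nor nucleophile.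

Step 10
Reactants: 15 1,8-diyne; 16 bis(pinacolboryl)acetylene
Product: 17 (11R)-11-(3,4-dimethoxyphenyl)-6,8-dimethoxy-2,3-bis(4,4,5,5-tetramethyl-1,3,2-dioxaborolan-2-yl)-10,11-dihydro-5H-dibenzo[a,d][7]annulen-5-one
Conditions: Cp*RuCl(cod) (10 mol %), 16 (3 equiv), ClCH2CH2Cl, 60 °C, 15 added by syringe pump over 10 h
Reagents that add atoms: none
Why: After loss of cod the Cp*RuCl fragment (divalent ruthenium) binds both terminal alkynes of 15 and couples them oxidatively at their inner carbons to a bicyclic ruthenacyclopentadiene (tetravalent ruthenium), after which 16 inserts into a Ru–C bond and reductive elimination releases the arene and the catalyst. The closest known reactions are Cp*RuCl(cod)-catalysed [2+2+2] cycloadditions of terminal alpha,omega-diynes with alkynylboronates and the cobalt- or rhodium-catalysed cyclotrimerisations in which a benzo-fused diyne closes a seven-membered ring together with the new arene. Ring F closes in the oxidative coupling, through the bond between the alkyne carbon on the carbonyl (M1) carbon and the alkyne carbon on M2, helped by a five-atom tether that ring D and the sp2 carbonyl carbon shorten and stiffen, and ring B closes in the insertion and reductive elimination, which join the two former alkyne CH carbons to the two boron-bearing carbons. No stereocentre is made, and M2, although propargylic and benzylic, is left alone by the neutral medium. The step needs cross-trimerisation to win over oligomerisation of 15, which is secured by keeping 15 dilute against a threefold excess of 16, an alkyne too bulky to trimerise by itself, and because 16 is symmetrical and the tether allows only the ortho-fused arene, no regiochemical question arises and boron ends up on exactly the two catechol carbons.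

Step 11
Reactants: 17 diboronate
Product: 18 (11R)-11-(3,4-dimethoxyphenyl)-2,3-dihydroxy-6,8-dimethoxy-10,11-dihydro-5H-dibenzo[a,d][7]annulen-5-one
Conditions: 30% H2O2, NaOH, THF–H2O, 0 °C, argon
Reagents that add atoms: hydrogen peroxide, OO
Why: Oxidation of arylboronates with basic hydrogen peroxide proceeds by 1,2-aryl migration from boron to oxygen at the same carbon, and the acyl group on ring B makes the resulting catechol less prone to over-oxidation during a short cold reaction.

Step 12
Reactants: 18 catechol
Product: 19 (11R)-11-(3,4-dimethoxyphenyl)-2,3,6,8-tetramethoxy-10,11-dihydro-5H-dibenzo[a,d][7]annulen-5-one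
Conditions: MeI, K2CO3, DMF, rt
Reagents that add atoms: iodomethane, CI
Why: Williamson etherification of the two acidic catechol hydroxyls brings ring B to the same methyl ether protection as rings D and E, and the diaryl ketone has no enolisable position.

Step 13
Reactants: 19 hexamethyl ether ketone
Product: 20 (11R)-11-(3,4-dimethoxyphenyl)-6-hydroxy-2,3,8-trimethoxy-10,11-dihydro-5H-dibenzo[a,d][7]annulen-5-one
Conditions: BCl3 (1.2 equiv), CH2Cl2, −78 to 0 °C; then H2O
Reagents that add atoms: none
Why: BCl3 chelates between the ketone oxygen and the neighbouring methoxy oxygen of ring D and chloride then removes only that methyl group, the well-known selective cleavage of aryl methyl ethers ortho to a carbonyl group, which singles out the oxygen that ring A must later replace.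

Step 14
Reactants: 20 ortho-hydroxy ketone
Product: 21 (11R)-11-(3,4-dimethoxyphenyl)-2,3,8-trimethoxy-5-oxo-10,11-dihydro-5H-dibenzo[a,d][7]annulen-6-yl triflate
Conditions: Tf2O, pyridine, CH2Cl2, 0 °C
Reagents that add atoms: triflic anhydride, O=S(=O)(OS(=O)(=O)C(F)(F)F)C(F)(F)F
Why: O-sulfonylation of the phenol installs the leaving group for ring C closure and at the same time masks an acidic OH that would otherwise consume Cp2TiMe2 and 9-BBN.

Step 15
Reactants: 21 keto triflate
Product: 22 (11R)-11-(3,4-dimethoxyphenyl)-2,3,8-trimethoxy-5-methylidene-10,11-dihydro-5H-dibenzo[a,d][7]annulen-6-yl triflate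
Conditions: Cp2TiMe2 (3 equiv), toluene, 75 °C, dark
Reagents that add atoms: dimethyltitanocene Cp2TiMe2, [CH3-].[CH3-].[Ti+4].c1cc[cH-]c1.c1cc[cH-]c1
Why: Petasis methylenation, in which Cp2Ti=CH2 formed by thermal loss of methane is non-basic and oxophilic enough to convert hindered and electron-rich diaryl ketones through an oxatitanacyclobutane while leaving aryl triflates and ethers alone.

Step 16
Reactants: 22 1,1-diarylethene; 23 1-iodo-3,5-dimethoxybenzene
Product: 25 (5S,11R)-5-(3,5-dimethoxybenzyl)-11-(3,4-dimethoxyphenyl)-2,3,8-trimethoxy-10,11-dihydro-5H-dibenzo[a,d][7]annulen-6-yl triflate, via B-alkyl-9-BBN adduct 24 (not isolated)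
Conditions: 9-BBN, THF, 60 °C; then 23, PdCl2(dppf) (5 mol %), Cs2CO3, DMF–H2O, 40 °C
Reagents that add atoms: 9-borabicyclo[3.3.1]nonane, B1C2CCCC1CCC2 (its boron unit is held only in 24)
Why: Hydroboration followed by B-alkyl Suzuki–Miyaura coupling, in which 9-BBN puts boron on the terminal carbon and delivers H to M1 by syn addition from the outer face of the boat-shaped ring F, the inner face being covered by ring E that sits pseudo-axially on M2 to escape the peri hydrogen of ring B, so that the hydrogens on M1 and M2 become cis (M1 S), and the aryl iodide adds to zerovalent palladium far faster than the hindered triflate, which therefore survives.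

Step 17
Reactants: 25 benzylated triflate
Product: 26 heptamethyl ether of the target (M1 S, M2 R)
Conditions: Pd(OAc)2 (10 mol %), PCy3·HBF4 (20 mol %), PivOH (30 mol %), K2CO3, DMA, 110 °C
Reagents that add atoms: none
Why: Intramolecular palladium-catalysed direct arylation by concerted metalation–deprotonation with pivalate as proton shuttle, in which oxidative addition into the C–OTf bond of ring D is followed by C–H cleavage at either of the two equivalent ring A positions ortho to the CH2 group, the only ones within reach, so that six-membered ring C closes without touching M1 or M2.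

Step 18
Reactants: 26 heptamethyl ether
Product: 27 CNP0306974.2 (target heptaphenol, M1 S, M2 R)
Conditions: BBr3 (14 equiv), CH2Cl2, −78 °C to rt; then H2O, argon
Reagents that add atoms: none
Why: Exhaustive aryl methyl ether cleavage with BBr3 is the standard last step for permethylated stilbenoid oligomers, removes all seven methyl groups by bromide attack on the boron-complexed ethers and leaves the two benzylic C–H stereocentres alone because they carry no leaving group.

Compound list
1 | homoveratric acid (3,4-dimethoxyphenylacetic acid) | OC(=O)Cc1ccc(OC)c(OC)c1 | starting material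
2 | (R)-4-benzyloxazolidin-2-one | O=C1N[C@H](Cc2ccccc2)CO1 | starting material
3 | (3,4-dimethoxyphenyl)acetic pivalic anhydride | CC(C)(C)C(=O)OC(=O)Cc1ccc(OC)c(OC)c1 | intermediate
4 | (R)-4-benzyl-3-[(3,4-dimethoxyphenyl)acetyl]oxazolidin-2-one | COc1ccc(CC(=O)N2C(=O)OC[C@H]2Cc2ccccc2)cc1OC | intermediate
5 | 3,5-dimethoxybenzyl bromide | COc1cc(CBr)cc(OC)c1 | starting material
6 | sodium (Z)-enolate of 4 | [Na+].[O-]/C(=C\c1ccc(OC)c(OC)c1)N1C(=O)OC[C@H]1Cc1ccccc1 | intermediate
7 | (R)-4-benzyl-3-[(R)-2-(3,4-dimethoxyphenyl)-3-(3,5-dimethoxyphenyl)propanoyl]oxazolidin-2-one | COc1cc(C[C@@H](C(=O)N2C(=O)OC[C@H]2Cc2ccccc2)c2ccc(OC)c(OC)c2)cc(OC)c1 | intermediate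
8 | (R)-2-(3,4-dimethoxyphenyl)-3-(3,5-dimethoxyphenyl)propan-1-ol | COc1cc(C[C@@H](CO)c2ccc(OC)c(OC)c2)cc(OC)c1 | intermediate
9 | (R)-2-(3,4-dimethoxyphenyl)-3-(3,5-dimethoxyphenyl)propanal | COc1cc(C[C@@H](C=O)c2ccc(OC)c(OC)c2)cc(OC)c1 | intermediate
10 | (S)-1,1-dibromo-3-(3,4-dimethoxyphenyl)-4-(3,5-dimethoxyphenyl)but-1-ene | COc1cc(C[C@@H](C=C(Br)Br)c2ccc(OC)c(OC)c2)cc(OC)c1 | intermediate
11 | (S)-3-(3,4-dimethoxyphenyl)-4-(3,5-dimethoxyphenyl)but-1-yne | COc1cc(C[C@@H](C#C)c2ccc(OC)c(OC)c2)cc(OC)c1 | intermediate
12 | 2-[(S)-2-(3,4-dimethoxyphenyl)but-3-ynyl]-4,6-dimethoxybenzaldehyde | O=Cc1c(OC)cc(OC)cc1C[C@@H](C#C)c1ccc(OC)c(OC)c1 | intermediate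
13 | ethynylmagnesium bromide | C#C[Mg]Br | starting material
14 | 1-{2-[(S)-2-(3,4-dimethoxyphenyl)but-3-ynyl]-4,6-dimethoxyphenyl}prop-2-yn-1-ol, both carbinol epimers | C#CC(O)c1c(OC)cc(OC)cc1C[C@@H](C#C)c1ccc(OC)c(OC)c1 | intermediate
15 | 1-{2-[(S)-2-(3,4-dimethoxyphenyl)but-3-ynyl]-4,6-dimethoxyphenyl}prop-2-yn-1-one (1,8-diyne, ynone carbonyl at the M1 carbon, ethynyl on M2) | C#CC(=O)c1c(OC)cc(OC)cc1C[C@@H](C#C)c1ccc(OC)c(OC)c1 | intermediate
16 | bis(pinacolboryl)acetylene | CC1(C)OB(C#CB2OC(C)(C)C(C)(C)O2)OC1(C)C | starting material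
17 | (11R)-11-(3,4-dimethoxyphenyl)-6,8-dimethoxy-2,3-bis(pinacolboryl)-10,11-dihydro-5H-dibenzo[a,d][7]annulen-5-one (C5 is the M1 carbon, C11 is M2, C1–C4 ring B, C6–C9 ring D) | O=C1c2cc(B3OC(C)(C)C(C)(C)O3)c(B3OC(C)(C)C(C)(C)O3)cc2[C@@H](c2ccc(OC)c(OC)c2)Cc2cc(OC)cc(OC)c21 | intermediate
18 | (11R)-11-(3,4-dimethoxyphenyl)-2,3-dihydroxy-6,8-dimethoxy-10,11-dihydro-5H-dibenzo[a,d][7]annulen-5-one | O=C1c2cc(O)c(O)cc2[C@@H](c2ccc(OC)c(OC)c2)Cc2cc(OC)cc(OC)c21 | intermediate
19 | (11R)-11-(3,4-dimethoxyphenyl)-2,3,6,8-tetramethoxy-10,11-dihydro-5H-dibenzo[a,d][7]annulen-5-one | O=C1c2cc(OC)c(OC)cc2[C@@H](c2ccc(OC)c(OC)c2)Cc2cc(OC)cc(OC)c21 | intermediate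
20 | (11R)-11-(3,4-dimethoxyphenyl)-6-hydroxy-2,3,8-trimethoxy-10,11-dihydro-5H-dibenzo[a,d][7]annulen-5-one | O=C1c2cc(OC)c(OC)cc2[C@@H](c2ccc(OC)c(OC)c2)Cc2cc(OC)cc(O)c21 | intermediate
21 | (11R)-11-(3,4-dimethoxyphenyl)-2,3,8-trimethoxy-5-oxo-10,11-dihydro-5H-dibenzo[a,d][7]annulen-6-yl triflate (numbering of 17 kept) | O=C1c2cc(OC)c(OC)cc2[C@@H](c2ccc(OC)c(OC)c2)Cc2cc(OC)cc(OS(=O)(=O)C(F)(F)F)c21 | intermediate
22 | (11R)-11-(3,4-dimethoxyphenyl)-2,3,8-trimethoxy-5-methylidene-10,11-dihydro-5H-dibenzo[a,d][7]annulen-6-yl triflate | C=C1c2cc(OC)c(OC)cc2[C@@H](c2ccc(OC)c(OC)c2)Cc2cc(OC)cc(OS(=O)(=O)C(F)(F)F)c21 | intermediate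
23 | 1-iodo-3,5-dimethoxybenzene | COc1cc(I)cc(OC)c1 | starting material
24 | (5S,11R)-5-[(9-borabicyclo[3.3.1]nonan-9-yl)methyl]-11-(3,4-dimethoxyphenyl)-2,3,8-trimethoxy-10,11-dihydro-5H-dibenzo[a,d][7]annulen-6-yl triflate | C1CC2CCCC(C1)B2C[C@H]1c2cc(OC)c(OC)cc2[C@@H](c2ccc(OC)c(OC)c2)Cc2cc(OC)cc(OS(=O)(=O)C(F)(F)F)c21 | intermediate
25 | (5S,11R)-5-(3,5-dimethoxybenzyl)-11-(3,4-dimethoxyphenyl)-2,3,8-trimethoxy-10,11-dihydro-5H-dibenzo[a,d][7]annulen-6-yl triflate | COc1cc(C[C@H]2c3cc(OC)c(OC)cc3[C@@H](c3ccc(OC)c(OC)c3)Cc3cc(OC)cc(OS(=O)(=O)C(F)(F)F)c32)cc(OC)c1 | intermediate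
26 | heptamethyl ether of the target (rings A–F complete, M1 S, M2 R) | COc1cc(OC)c2c(c1)C[C@H]1c3cc(OC)c(OC)cc3[C@@H](c3ccc(OC)c(OC)c3)Cc3cc(OC)cc-2c31 | intermediate
27 | CNP0306974.2 (M1 S, M2 R, methine hydrogens cis on ring F) | Oc1cc(O)c2c(c1)C[C@H]1c3cc(O)c(O)cc3[C@@H](c3ccc(O)c(O)c3)Cc3cc(O)cc-2c31 | target

Total step count: 18. Longest linear sequence: 18 steps (from 1 to 27). Compounds 2, 5, 13, 16 and 23 enter as purchased reagents.

Steps most likely to fail

Step 10. Oxidative coupling across the five-atom tether may be slower than intermolecular coupling of the activated ynone alkyne, so 15 would oligomerise. Insertion of the bulky internal alkyne into the ruthenacycle may also lag.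
- The fallback builds ring B by a Diels–Alder reaction and closes ring F separately by acylation.
- It sets out from 11. Deprotonation with n-BuLi and quenching with methyl chloroformate should give methyl (R)-4-(3,4-dimethoxyphenyl)-5-(3,5-dimethoxyphenyl)pent-2-ynoate F1.
- Heating F1 with 2,3-dimethoxybuta-1,3-diene should give the cyclohexa-1,4-diene adduct F2, and DDQ should aromatise it to the 4,5-dimethoxybenzoate F3.
- LiOH should then give the benzoic acid F4.
- Intramolecular Friedel–Crafts acylation with trifluoroacetic anhydride in CH2Cl2 should close ring F at the ring D carbon that both methoxy groups activate. This carbon should react ahead of the singly activated ring E.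
- The fallback comes back to the route at 19.

Step 16. Hydroboration of the hindered 1,1-diarylethene may be sluggish. Facial discrimination may erode if ring F populates a conformer with ring E pseudo-equatorial. Some oxidative addition into the triflate may also compete.
- The fallback brings in the carbon first and the hydrogen last by an ionic route. It sets out from 21 and from 5.
- Magnesium converts 5 into 3,5-dimethoxybenzylmagnesium bromide F5, which should add to the non-enolisable ketone of 21 at low temperature to give the tertiary dibenzylic alcohol F6.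
- Ionic hydrogenation (Et3SiH in excess, CF3CO2H, CH2Cl2, −40 °C) should ionise F6 to the planar M1 cation and deliver hydride from the face away from ring E.
- This selectivity can be tuned through the size of the silane, and no bulky borane is needed at the crowded carbon.
- The fallback comes back to the route at 25.

Step 4. Enolisation of the alpha-aryl aldehyde during oxidation, handling and olefination may erode the configuration at M2.
- The fallback avoids any carbonyl group next to M2 and sets the centre by catalyst control. It sets out from 5.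
- Zinc insertion (Zn, LiCl, THF) should give 3,5-dimethoxybenzylzinc bromide F7, which should add to 3-(trimethylsilyl)propynal to give the racemic propargylic alcohol F8.
- An Appel reaction (CBr4, PPh3) should give the racemic propargylic bromide F9.
- An enantioconvergent nickel-catalysed Negishi arylation follows (NiCl2·glyme, chiral pybox ligand of the enantiomeric series that leads to the required sense). The coupling partner is ethyl(3,4-dimethoxyphenyl)zinc F10, made from 3,4-dimethoxyphenylboronic acid and ZnEt2. This should give the silylated alkyne F11.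
- K2CO3 in MeOH removes the silyl group, and the fallback comes back to the route at 11.

Further compounds
F1 | step 10 | methyl (R)-4-(3,4-dimethoxyphenyl)-5-(3,5-dimethoxyphenyl)pent-2-ynoate | COc1cc(C[C@@H](C#CC(=O)OC)c2ccc(OC)c(OC)c2)cc(OC)c1
F2 | step 10 | methyl 2-[(1R)-1-(3,4-dimethoxyphenyl)-2-(3,5-dimethoxyphenyl)ethyl]-4,5-dimethoxycyclohexa-1,4-diene-1-carboxylate | COC(=O)C1=C(CC(OC)=C(OC)C1)[C@H](Cc1cc(OC)cc(OC)c1)c1ccc(OC)c(OC)c1
F3 | step 10 | methyl 2-[(1R)-1-(3,4-dimethoxyphenyl)-2-(3,5-dimethoxyphenyl)ethyl]-4,5-dimethoxybenzoate | COC(=O)c1cc(OC)c(OC)cc1[C@H](Cc1cc(OC)cc(OC)c1)c1ccc(OC)c(OC)c1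
F4 | step 10 | 2-[(1R)-1-(3,4-dimethoxyphenyl)-2-(3,5-dimethoxyphenyl)ethyl]-4,5-dimethoxybenzoic acid | OC(=O)c1cc(OC)c(OC)cc1[C@H](Cc1cc(OC)cc(OC)c1)c1ccc(OC)c(OC)c1
F5 | step 16 | 3,5-dimethoxybenzylmagnesium bromide | COc1cc(C[Mg]Br)cc(OC)c1
F6 | step 16 | (11R)-5-(3,5-dimethoxybenzyl)-11-(3,4-dimethoxyphenyl)-5-hydroxy-2,3,8-trimethoxy-10,11-dihydro-5H-dibenzo[a,d][7]annulen-6-yl triflate (carbinol configuration without consequence) | COc1cc(CC2(O)c3cc(OC)c(OC)cc3[C@@H](c3ccc(OC)c(OC)c3)Cc3cc(OC)cc(OS(=O)(=O)C(F)(F)F)c32)cc(OC)c1
F7 | step 4 | 3,5-dimethoxybenzylzinc bromide | COc1cc(C[Zn]Br)cc(OC)c1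
F8 | step 4 | racemic 1-(3,5-dimethoxyphenyl)-4-(trimethylsilyl)but-3-yn-2-ol | COc1cc(CC(O)C#C[Si](C)(C)C)cc(OC)c1
F9 | step 4 | racemic [3-bromo-4-(3,5-dimethoxyphenyl)but-1-ynyl]trimethylsilane | COc1cc(CC(Br)C#C[Si](C)(C)C)cc(OC)c1
F10 | step 4 | ethyl(3,4-dimethoxyphenyl)zinc | CC[Zn]c1ccc(OC)c(OC)c1
F11 | step 4 | (R)-[3-(3,4-dimethoxyphenyl)-4-(3,5-dimethoxyphenyl)but-1-ynyl]trimethylsilane | COc1cc(C[C@@H](C#C[Si](C)(C)C)c2ccc(OC)c(OC)c2)cc(OC)c1
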